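**Retrosynthetic overview**
- The strategy rests on the oxolane ring O1–C2–C3–C4–C5. C2 is a benzylic CH bonded to O1, and C5 is an O-bound CH2 that can be carried as an ester carbonyl. O1–C5 can therefore be closed by acylation from a C2 alkoxide generated by reducing a C2 aryl ketone.
- Target ⇐ benzyl-protected oxolane diol ⇐ silyloxy lactone ester. The endgame takes the C5 lactone carbonyl to CH2 via the lactol, reduces the C3 ester to CH2OH, and removes the silyl and benzyl groups.
- Silyloxy lactone ester ⇐ acyclic aryl keto diester, by asymmetric transfer hydrogenation with lactonisation in the same flask. This forms C2–H and O1–C5, closes the only ring, and sets C2.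
- Keto diester ⇐ O-benzylvanillin + 3-arylmethyl-2-oxosuccinate, by dynamic kinetic cross-benzoin (C2–C3 bond, sets C3 and C4). The oxosuccinate ⇐ O-benzyl dihydroferulate + dimethyl oxalate, by Claisen condensation (C3–C4 bond).

Key step: step 6

Remarks on the chemistry:
- Ring numbering O1, C2 (aryl), C3 (quaternary), C4 (arylmethyl), C5 is used for all intermediates.
- The C3 oxygen is carried as a triethylsilyl ether, which should tolerate formic acid and the later Lewis acid better than a trimethylsilyl ether.
- The hand of the triazolium salt in step 4 cannot be predicted with confidence. It is to be fixed in a pilot run by correlating the configuration of 7; both antipodes are commercial.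

**Step 1**
Reactants: 1 3-(4-hydroxy-3-methoxyphenyl)propanoic acid
Product: 2 methyl 3-(4-hydroxy-3-methoxyphenyl)propanoate
Conditions: MeOH, H2SO4 (cat.), reflux
Reagents that add atoms: methanol, CO
Why: Fischer esterification, driven by methanol as solvent; the phenol is inert under acid catalysis.

**Step 2**
Reactants: 2 methyl 3-(4-hydroxy-3-methoxyphenyl)propanoate
Product: 3 methyl 3-[4-(benzyloxy)-3-methoxyphenyl]propanoate
Conditions: BnBr, K2CO3, DMF, rt
Reagents that add atoms: benzyl bromide, BrCc1ccccc1
Why: Williamson etherification of the phenoxide with a benzylic bromide; the methyl ester is stable to carbonate.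

**Step 3**
Reactants: 3 methyl 3-[4-(benzyloxy)-3-methoxyphenyl]propanoate; 4 dimethyl oxalate
Product: 5 dimethyl 2-[4-(benzyloxy)-3-methoxybenzyl]-3-oxobutanedioate (racemic, keto–enol mixture)
Conditions: NaOMe (1.2 equiv), 4 (1.5 equiv), THF, 0 °C → rt; cold 1 M HCl
Reagents that add atoms: none
Why: Crossed Claisen condensation, in which the enolate of 3 attacks the non-enolisable and more electrophilic oxalate and formation of the stabilised product enolate pulls the equilibrium, so that acidification should give 5 as a freely racemising keto–enol mixture.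

**Step 4**
Reactants: 5 dimethyl 2-[4-(benzyloxy)-3-methoxybenzyl]-3-oxobutanedioate; 6 4-(benzyloxy)-3-methoxybenzaldehyde
Product: 7 dimethyl (2R,3R)-2-[4-(benzyloxy)-3-methoxybenzoyl]-3-[4-(benzyloxy)-3-methoxybenzyl]-2-hydroxybutanedioate
Conditions: aminoindanol-derived N-C6F5 triazolium tetrafluoroborate (15 mol %), K2CO3 (15 mol %), MTBE, rt
Reagents that add atoms: none
Why: NHC-catalysed cross-benzoin in its dynamic kinetic form (closest precedent: configurationally labile β-halo α-keto esters), in which the Breslow intermediate from 6 adds to the ketone of 5, which is more electrophilic than the aldehyde, while 5 racemises through its enol; the chiral triazolylidene fixes the carbinol centre (ring C3), and a polar Felkin–Anh approach anti to the C5 ester, with hydrogen beside the trajectory, selects the enantiomer of 5 that gives the ring C4 configuration.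

**Step 5**
Reactants: 7 dimethyl (2R,3R)-2-[4-(benzyloxy)-3-methoxybenzoyl]-3-[4-(benzyloxy)-3-methoxybenzyl]-2-hydroxybutanedioate
Product: 8 dimethyl (2R,3R)-2-[4-(benzyloxy)-3-methoxybenzoyl]-3-[4-(benzyloxy)-3-methoxybenzyl]-2-[(triethylsilyl)oxy]butanedioate
Conditions: TESOTf, 2,6-lutidine, CH2Cl2, −78 → 0 °C
Reagents that add atoms: triethylsilyl trifluoromethanesulfonate, CC[Si](CC)(CC)OS(=O)(=O)C(F)(F)F
Why: Silyl triflate silylation of a hindered tertiary alcohol; it blocks retro-benzoin and α-ketol rearrangement, removes the hydroxyl that could direct hydride to the wrong face, and later shields the C3 ester, with no stereocentre touched.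

**Step 6**
Reactants: 8 dimethyl (2R,3R)-2-[4-(benzyloxy)-3-methoxybenzoyl]-3-[4-(benzyloxy)-3-methoxybenzyl]-2-[(triethylsilyl)oxy]butanedioate
Product: 10 methyl (2R,3R,4R)-2-[4-(benzyloxy)-3-methoxyphenyl]-4-[4-(benzyloxy)-3-methoxybenzyl]-5-oxo-3-[(triethylsilyl)oxy]oxolane-3-carboxylate, via hydroxy diester 9 (not isolated)
Conditions: RuCl[(S,S)-Teth-TsDPEN] (3 mol %), HCO2H/Et3N (5:2), EtOAc, 40 °C
Reagents that add atoms: none
Why: The ruthenium amide takes hydrogen from formate and passes the Ru–H/N–H pair to the C2 carbonyl through a six-membered outer-sphere transition state, and the C2 hydroxyl of 9 then adds to the C5 ester carbonyl with loss of methanol. The closest known reaction type is the asymmetric transfer hydrogenation of aryl γ-keto esters that lactonise in the same flask. The ring closes by 5-exo-trig acyl substitution of O1 on C5; attack on the C3 ester would need a four-membered ring and should not compete. C2 is set by the (S,S) catalyst, which through the usual edge-to-face contact between the substrate aryl and the η6-arene should deliver hydride to the Si face of the ketone (O > C3 > aryl) and give 2R, the aryl cis to the C3 oxygen. The substrate should lean the same way by a Felkin arrangement (branched C4 carbon anti to the incoming hydride, C3 ester inside, small siloxy oxygen beside the aryl), so catalyst and substrate are expected to be matched; no metal chelate is invoked because the ketone does not bind to ruthenium. The step needs facial selectivity at a hindered, electron-rich aryl ketone and survival of the C4 centre and the silyl ether, which the buffered medium and the tertiary position of the silyl ether should secure.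

**Step 7**
Reactants: 10 methyl (2R,3R,4R)-2-[4-(benzyloxy)-3-methoxyphenyl]-4-[4-(benzyloxy)-3-methoxybenzyl]-5-oxo-3-[(triethylsilyl)oxy]oxolane-3-carboxylate
Product: 11 methyl (2R,3R,4R)-2-[4-(benzyloxy)-3-methoxyphenyl]-4-[4-(benzyloxy)-3-methoxybenzyl]-5-hydroxy-3-[(triethylsilyl)oxy]oxolane-3-carboxylate (anomeric mixture)
Conditions: DIBAL-H (1.2 equiv), toluene, −78 °C; Rochelle salt
Reagents that add atoms: none
Why: Partial reduction of a γ-lactone to the lactol, where the aluminium hemiacetal is stable at −78 °C and the lactone carbonyl should react well before the methyl ester, which sits on the fully substituted silyloxy carbon C3 and is shielded like a pivalate; the mixture at C5 is of no consequence.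

**Step 8**
Reactants: 11 methyl (2R,3R,4R)-2-[4-(benzyloxy)-3-methoxyphenyl]-4-[4-(benzyloxy)-3-methoxybenzyl]-5-hydroxy-3-[(triethylsilyl)oxy]oxolane-3-carboxylate
Product: 12 methyl (2R,3R,4S)-2-[4-(benzyloxy)-3-methoxyphenyl]-4-[4-(benzyloxy)-3-methoxybenzyl]-3-[(triethylsilyl)oxy]oxolane-3-carboxylate
Conditions: Et3SiH, BF3·OEt2, CH2Cl2, −78 → −40 °C
Reagents that add atoms: none
Why: Ionic hydrogenation of a lactol, in which the Lewis acid ionises C5–OH to the cyclic oxocarbenium ion and triethylsilane delivers hydride, so both anomers converge on the C5 methylene; the benzylic C2–O1 bond should hold because the two electron-withdrawing groups on C3 disfavour a cation at C2.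

**Step 9**
Reactants: 12 methyl (2R,3R,4S)-2-[4-(benzyloxy)-3-methoxyphenyl]-4-[4-(benzyloxy)-3-methoxybenzyl]-3-[(triethylsilyl)oxy]oxolane-3-carboxylate
Product: 13 methyl (2R,3R,4S)-2-[4-(benzyloxy)-3-methoxyphenyl]-4-[4-(benzyloxy)-3-methoxybenzyl]-3-hydroxyoxolane-3-carboxylate
Conditions: TBAF, AcOH, THF, 0 °C → rt
Reagents that add atoms: none
Why: Fluoride-driven desilylation buffered with acetic acid; it is placed before the hydride reduction so that no 1,2-silyl shift to a new primary alkoxide can occur.

**Step 10**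
Reactants: 13 methyl (2R,3R,4S)-2-[4-(benzyloxy)-3-methoxyphenyl]-4-[4-(benzyloxy)-3-methoxybenzyl]-3-hydroxyoxolane-3-carboxylate
Product: 14 (2R,3S,4S)-2-[4-(benzyloxy)-3-methoxyphenyl]-4-[4-(benzyloxy)-3-methoxybenzyl]-3-(hydroxymethyl)oxolan-3-ol
Conditions: LiAlH4, THF, 0 °C → rt; Fieser work-up
Reagents that add atoms: none
Why: Hydride reduction of an α-hydroxy ester to the 1,2-diol, assisted by the neighbouring alkoxide; ethers and stereocentres are untouched (the C3 descriptor changes only through CIP priorities).

**Step 11**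
Reactants: 14 (2R,3S,4S)-2-[4-(benzyloxy)-3-methoxyphenyl]-4-[4-(benzyloxy)-3-methoxybenzyl]-3-(hydroxymethyl)oxolan-3-ol
Product: 15 (2R,3S,4S)-2-(4-hydroxy-3-methoxyphenyl)-4-(4-hydroxy-3-methoxybenzyl)-3-(hydroxymethyl)oxolan-3-ol
Conditions: H2 (1 atm), 10% Pd/C, EtOAc–MeOH, rt
Reagents that add atoms: none
Why: Catalytic hydrogenolysis of the two aryl benzyl ethers, which should be much faster under neutral conditions than cleavage of the cyclic dialkyl benzylic ether at C2, so the reaction is stopped once the benzyl groups are gone.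

**Compound list**
1 | 3-(4-hydroxy-3-methoxyphenyl)propanoic acid | OC(=O)CCc1ccc(O)c(OC)c1 | starting material
2 | methyl 3-(4-hydroxy-3-methoxyphenyl)propanoate | COC(=O)CCc1ccc(O)c(OC)c1 | intermediate
3 | methyl 3-[4-(benzyloxy)-3-methoxyphenyl]propanoate | COC(=O)CCc1ccc(OCc2ccccc2)c(OC)c1 | intermediate
4 | dimethyl oxalate | COC(=O)C(=O)OC | starting material
5 | dimethyl 2-[4-(benzyloxy)-3-methoxybenzyl]-3-oxobutanedioate (racemic, keto–enol mixture) | COC(=O)C(=O)C(Cc1ccc(OCc2ccccc2)c(OC)c1)C(=O)OC | intermediate
6 | 4-(benzyloxy)-3-methoxybenzaldehyde | COc1cc(C=O)ccc1OCc1ccccc1 | starting material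
7 | dimethyl (2R,3R)-2-[4-(benzyloxy)-3-methoxybenzoyl]-3-[4-(benzyloxy)-3-methoxybenzyl]-2-hydroxybutanedioate | COC(=O)[C@H](Cc1ccc(OCc2ccccc2)c(OC)c1)[C@](O)(C(=O)OC)C(=O)c1ccc(OCc2ccccc2)c(OC)c1 | intermediate
8 | dimethyl (2R,3R)-2-[4-(benzyloxy)-3-methoxybenzoyl]-3-[4-(benzyloxy)-3-methoxybenzyl]-2-[(triethylsilyl)oxy]butanedioate | COC(=O)[C@H](Cc1ccc(OCc2ccccc2)c(OC)c1)[C@](O[Si](CC)(CC)CC)(C(=O)OC)C(=O)c1ccc(OCc2ccccc2)c(OC)c1 | intermediate
9 | dimethyl (2R,3R)-2-[(R)-[4-(benzyloxy)-3-methoxyphenyl](hydroxy)methyl]-3-[4-(benzyloxy)-3-methoxybenzyl]-2-[(triethylsilyl)oxy]butanedioate | COC(=O)[C@H](Cc1ccc(OCc2ccccc2)c(OC)c1)[C@](O[Si](CC)(CC)CC)(C(=O)OC)[C@H](O)c1ccc(OCc2ccccc2)c(OC)c1 | intermediate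
10 | methyl (2R,3R,4R)-2-[4-(benzyloxy)-3-methoxyphenyl]-4-[4-(benzyloxy)-3-methoxybenzyl]-5-oxo-3-[(triethylsilyl)oxy]oxolane-3-carboxylate | O=C1O[C@H](c2ccc(OCc3ccccc3)c(OC)c2)[C@@](O[Si](CC)(CC)CC)(C(=O)OC)[C@H]1Cc1ccc(OCc2ccccc2)c(OC)c1 | intermediate
11 | methyl (2R,3R,4R)-2-[4-(benzyloxy)-3-methoxyphenyl]-4-[4-(benzyloxy)-3-methoxybenzyl]-5-hydroxy-3-[(triethylsilyl)oxy]oxolane-3-carboxylate (anomeric mixture) | OC1O[C@H](c2ccc(OCc3ccccc3)c(OC)c2)[C@@](O[Si](CC)(CC)CC)(C(=O)OC)[C@H]1Cc1ccc(OCc2ccccc2)c(OC)c1 | intermediate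
12 | methyl (2R,3R,4S)-2-[4-(benzyloxy)-3-methoxyphenyl]-4-[4-(benzyloxy)-3-methoxybenzyl]-3-[(triethylsilyl)oxy]oxolane-3-carboxylate | C1O[C@H](c2ccc(OCc3ccccc3)c(OC)c2)[C@@](O[Si](CC)(CC)CC)(C(=O)OC)[C@H]1Cc1ccc(OCc2ccccc2)c(OC)c1 | intermediate
13 | methyl (2R,3R,4S)-2-[4-(benzyloxy)-3-methoxyphenyl]-4-[4-(benzyloxy)-3-methoxybenzyl]-3-hydroxyoxolane-3-carboxylate | C1O[C@H](c2ccc(OCc3ccccc3)c(OC)c2)[C@@](O)(C(=O)OC)[C@H]1Cc1ccc(OCc2ccccc2)c(OC)c1 | intermediate
14 | (2R,3S,4S)-2-[4-(benzyloxy)-3-methoxyphenyl]-4-[4-(benzyloxy)-3-methoxybenzyl]-3-(hydroxymethyl)oxolan-3-ol | C1O[C@H](c2ccc(OCc3ccccc3)c(OC)c2)[C@@](O)(CO)[C@H]1Cc1ccc(OCc2ccccc2)c(OC)c1 | intermediate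
15 | (2R,3S,4S)-2-(4-hydroxy-3-methoxyphenyl)-4-(4-hydroxy-3-methoxybenzyl)-3-(hydroxymethyl)oxolan-3-ol | COc1cc(C[C@H]2CO[C@H](c3ccc(O)c(OC)c3)[C@@]2(O)CO)ccc1O | target

**Step count**
Total steps: 11. Longest linear sequence: 11 steps (1 → 15); 4 and 6 are purchased.

**Steps most likely to fail**

1. Step 6. Hydride transfer to a ketone that is flanked by a fully substituted carbon and conjugated to an electron-rich arene may be slow. The face preferred by the catalyst may also not coincide with the face preferred by the substrate, and the silyl ether may erode in formic acid.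
Fallback: it sets out from 8 and comes back at 10, and replaces catalyst control by substrate control. Compound 8 is reduced with a small, non-chelating borohydride (Bu4NBH4 or NaBH4, CH2Cl2–MeOH, −40 °C), which by the Felkin arrangement described in step 6 should attack the same Si face. This gives hydroxy diester 9, now handled as a crude product. Ring closure is then completed in a separate operation with catalytic PPTS in toluene at 60 °C to give 10, and any C2 epimer is removed as the diastereomeric lactone by chromatography. The free ketol 7 is not used as substrate, because chelated or hydroxyl-bound hydride delivery would be expected to favour the other face.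

2. Step 4. The oxosuccinate may rest as its enol or enolate and escape the Breslow intermediate. Retro-benzoin equilibration or a weak Felkin preference at C4 may also leave the adduct as a mixture of diastereomers.
Fallback: it sets out from 6 and 3 and comes back at 7, making the C3–C4 bond by an aldol reaction instead of the C2–C3 bond by umpolung. Aldehyde 6 is homologated with methyl diazoacetate (NbCl5 or SnCl2 cat., CH2Cl2, Roskamp reaction) to methyl 3-[4-(benzyloxy)-3-methoxyphenyl]-3-oxopropanoate F1. F1 is oxidised with Dess–Martin periodinane and pyridine to the vicinal tricarbonyl methyl 3-[4-(benzyloxy)-3-methoxyphenyl]-2,3-dioxopropanoate F2, which is dried free of its hydrate before use. The lithium enolate of 3 (LDA, THF, −78 °C) should add to the central, most electrophilic carbonyl of F2 to give dimethyl 2-[4-(benzyloxy)-3-methoxybenzoyl]-3-[4-(benzyloxy)-3-methoxybenzyl]-2-hydroxybutanedioate as a mixture of stereoisomers F3. This aldol is not stereocontrolled: the (2R*,3R*) pair would be separated by chromatography and resolved on a chiral stationary phase to give 7.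

3. Step 8. The Lewis acid may ionise the benzylic C2–O1 bond beside the electron-rich arene, which would epimerise C2 or open the ring reductively, or it may strip the silyl ether.
Fallback: it sets out from 11 and comes back at 12, closing the ether by displacement without a Lewis acid. Lactol 11 is reduced through its open hydroxy aldehyde form with NaBH4 (MeOH, 0 °C) to methyl (2R,3S)-2-[(R)-[4-(benzyloxy)-3-methoxyphenyl](hydroxy)methyl]-3-[4-(benzyloxy)-3-methoxybenzyl]-4-hydroxy-2-[(triethylsilyl)oxy]butanoate F4. Treatment with TsCl in pyridine (0 → 50 °C) should sulfonylate only the primary hydroxyl, giving the 4-O-tosylate F5. The C2 hydroxyl then displaces the tosylate in a 5-exo-tet closure that leaves the C2–O bond and its configuration untouched, giving 12.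

**Further compounds**
F0 | step 6 | none | none
F1 | step 4 | methyl 3-[4-(benzyloxy)-3-methoxyphenyl]-3-oxopropanoate | COC(=O)CC(=O)c1ccc(OCc2ccccc2)c(OC)c1
F2 | step 4 | methyl 3-[4-(benzyloxy)-3-methoxyphenyl]-2,3-dioxopropanoate | COC(=O)C(=O)C(=O)c1ccc(OCc2ccccc2)c(OC)c1
F3 | step 4 | dimethyl 2-[4-(benzyloxy)-3-methoxybenzoyl]-3-[4-(benzyloxy)-3-methoxybenzyl]-2-hydroxybutanedioate, mixture of stereoisomers | COC(=O)C(Cc1ccc(OCc2ccccc2)c(OC)c1)C(O)(C(=O)OC)C(=O)c1ccc(OCc2ccccc2)c(OC)c1
F4 | step 8 | methyl (2R,3S)-2-[(R)-[4-(benzyloxy)-3-methoxyphenyl](hydroxy)methyl]-3-[4-(benzyloxy)-3-methoxybenzyl]-4-hydroxy-2-[(triethylsilyl)oxy]butanoate | OC[C@H](Cc1ccc(OCc2ccccc2)c(OC)c1)[C@](O[Si](CC)(CC)CC)(C(=O)OC)[C@H](O)c1ccc(OCc2ccccc2)c(OC)c1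
F5 | step 8 | methyl (2R,3S)-2-[(R)-[4-(benzyloxy)-3-methoxyphenyl](hydroxy)methyl]-3-[4-(benzyloxy)-3-methoxybenzyl]-4-[(4-methylbenzenesulfonyl)oxy]-2-[(triethylsilyl)oxy]butanoate | Cc1ccc(cc1)S(=O)(=O)OC[C@H](Cc1ccc(OCc2ccccc2)c(OC)c1)[C@](O[Si](CC)(CC)CC)(C(=O)OC)[C@H](O)c1ccc(OCc2ccccc2)c(OC)c1
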